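## Analysis of the target

Target 19 is a flavonol: a 4H-chromen-4-one whose benzo ring A is fused to the pyranone ring C, with the 4-methoxyphenyl ring B on C2, an enolic hydroxyl on C3, a hydroxyl on C5 hydrogen-bonded to the C4 carbonyl, and a methoxy group on C7. C8, the ring A carbon between C8a (bearing O1) and C7, carries a 1-(4-hydroxyphenyl)ethyl group whose methine carbon is the only stereocentre; it is (R) (ring A > ring D > CH3 > H) and, having no partner, must be set by a chiral reagent or catalyst. The centre differs from its mirror image only in the places of CH3 and H on a carbon held between two oxygenated aryl rings, which gives most asymmetric methods little to grip. The sensitive points are the free phenols, the oxidisable 3-hydroxypyranone, the two methyl ethers that must survive while C5 is unmasked, and above all the C8–CH bond: ring A is a phloroglucinol ether, so ipso-protonation at C8 and loss of a para-oxygenated 1-arylethyl cation would racemise or remove the side chain under strong acid. Two regiochemical demands add to the difficulty: the side chain must sit at C8 and not C6, and the acyl carbon of ring C must enter at C4a, on a ring whose free positions are almost equally activated. The strategy rests on ring D: it is a para-hydroxyphenyl group bonded directly to the stereocentre, so removing CH3 from the methine turns ring D into the cyclohexadienone of a para-quinone methide whose exocyclic carbon carries only H and ring A. The three oxygens of ring A stand ortho and para to C8 and stabilise that quinone methide by donation, and the symmetric quinoid ring leaves it without E/Z isomers, so the CH–CH3 bond and the stereocentre can be made together by an enantioselective 1,6-addition of a methyl group.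

## Retrosynthetic reasoning

19 to 18. The last bond cut is O–CH3 at C5. A methyl ether there needs no separate protecting group through the basic and oxidative steps, and its place next to the C4 carbonyl makes it the one ether a chelating boron Lewis acid removes. The forward step must spare the C7 and ring B methyl ethers and the stereocentre.

18 to 16. Ring C is opened at O1–C2 and the C3 oxygen is removed, which leads to chalcone 16. The forward reaction is an alkaline peroxide oxidative cyclisation through dihydroflavonol 17. It must close the six-membered ring at the β-carbon in preference to the five-membered alternative.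

16 to 13 and 14. The enone double bond is cut, so that ring B and C2 arrive as aldehyde 14 and ring A keeps a methyl ketone. The ring D acetate of 13 is lost in the same basic medium (through 15), so the chalcone already carries the free ring D phenol of the target.

13 to 11. The C4a–acetyl bond is cut. The free C8a hydroxyl of 11 directs acylation to its only open ortho position and holds the product as boron chelate 12. The same acylating agent caps the ring D phenol, which lowers the donor power of ring D in the one Lewis-acidic step that precedes deactivation of ring A. An acetyl group placed earlier would weaken ring A as a donor in the quinone methide and would compete as an electrophile when ring D is attached.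

11 to 10. The O-allyl bond is cut. Allyl is orthogonal to the methyl ethers, inert to the organomagnesium, fluoride and organozinc steps, and leaves under zerovalent palladium without acid.

10 to 7 and 8. This is the key cut, the methine–CH3 bond. It is the only bond at the stereocentre whose removal leaves an achiral electrophile with a single geometry; cutting toward either aryl ring would require a configurationally labile benzylic cation or anion. The forward step must deliver the methyl group of 8 to one face of the exocyclic carbon of 7 and give ring D back as a phenolate (9).

7 to 6. The quinone methide is stored as a doubly masked hydrate, a benzylic acetate with ring D as its silyl ether. Fluoride removes silicon and the phenoxide expels acetate. This avoids acid, under which the benzhydryl cation would alkylate the nucleophilic free positions of ring A in a second molecule.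

6 to 2 and 3. The bond from the benzylic carbon to ring D is cut: the aryl Grignard reagent 4 from bromide 3 adds to aldehyde 2, and alkoxide 5 is acetylated in the flask. The aldehyde carbon of 2 already sits between the two differentiated oxygens of ring A, which fixes the C8 regiochemistry for the whole route.

2 to 1. The O-allyl bond is cut. Phenol 1 has its one free hydroxyl where O1 is needed and methyl ethers at the future C5 and C7.

## Alternatives that were turned down

Alternative 1: Ring A is built instead of bought, by cutting three of its bonds (C8a–C8, C6–C7, C4a–C8a). Heating 3-ethoxycyclobut-2-en-1-one A2 with the enantioenriched siloxyalkyne A3 would open the four-membered ring to a vinylketene, join it to the alkyne, and after a second ring opening close ring A by six-electron electrocyclisation to phenol A1 (Danheiser benzannulation).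
- For: the reaction type is established. The three oxygens of ring A emerge differentiated. The crowded C8 substituent is placed with full regiocontrol because it rides in on the alkyne, and the stereocentre never meets an electrophilic substitution.
- Against: the stereocentre must already exist in A3, a benzylic, propargylic centre that needs its own asymmetric synthesis and several steps to the silyl ynol ether. A branched substituent on the alkyne slows the ketene addition. The oxygen pattern of A1 (silyl at C7, ethyl at C5) is not that of the target, so protecting groups must be exchanged. Rings B and C remain to be made as in the chosen route.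
- Comparison: Alternative 1 is stronger in precedent for its key step and in regiochemical certainty. The chosen route offers instead a stereocentre made catalytically on an achiral intermediate three steps from catalogue aromatics, the methyl ethers in place from the start, and a clearly shorter sequence.

Alternative 2: The stereocentre is set on an open chain and ring D is grown onto it, cutting all six ring D carbons. The enamine of aldehyde A5 would add through its α-carbon to but-3-en-2-one A6 and the keto aldehyde would close by aldol condensation to cyclohexenone A4, which must then be dehydrogenated to the phenol.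
- For: the aryl–CH(CH3) centre of A5 is accessible by dependable asymmetric conjugate addition, and the annulation is a known organocatalytic form of the Robinson annulation.
- Against: a para-hydroxyphenyl ring, the cheapest part of the molecule, is assembled atom by atom, and the ring stereocentre of A4 is made only to be destroyed. The dehydrogenation needs an oxidant or a hot palladium catalyst beside a trialkoxyarene. As soon as ring D is aromatic, the methine hydrogen is doubly benzylic and para to a phenol; its loss gives a quinone methide and erases the stereocentre.
- Comparison: Alternative 2 is stronger in that its enantioselective step has precedent. The chosen route uses the same quinone methide relationship constructively, takes ring D from a commercial bromophenol ether and is several steps shorter.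

Alternative 3: The bond from the stereocentre to ring D is cut on a coumarin. A catalyst from Rh(acac)(C2H4)2 A10 and a chiral bisphosphine would add [4-(benzyloxy)phenyl]boronic acid A9 to C4 of 5,7-dimethoxy-2H-chromen-2-one A8 to give chromanone A7.
- For: asymmetric conjugate arylation of coumarins is an established, highly enantioselective reaction type and A8 is a catalogue compound. The lactone oxygen of A7 is the future O1, so it is differentiated from the two methyl ethers without a protecting group.
- Against: A7 has one carbon too many. The CH2 beside the stereocentre must end as CH3, so the lactone has to be opened, the phenol capped against relactonisation, and the carboxyl carbon excised by radical decarboxylation. The primary radical next to a diarylmethine can undergo a 1,2-aryl shift unless hydrogen transfer is very fast. The 5-methoxy group peri to C4 and the electron-rich ring also lower the acceptor reactivity.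
- Comparison: Alternative 3 is stronger in precedent and in differentiating the oxygens. The chosen route forms the C–CH3 bond itself, deletes no carbon, needs no radical step and is shorter, at the price of an untested catalytic step.

Key step: step 4

Assumption: the sense of induction of the copper–phosphoramidite catalyst in step 4 cannot be derived from structure alone, so the ligand enantiomer meant is the one that gives the (R) centre; silyl ether 3 is taken as a catalogue chemical (one silylation from 4-bromophenol).

## Route

Step 1
Reactants: 1 2-hydroxy-4,6-dimethoxybenzaldehyde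
Product: 2 2-(allyloxy)-4,6-dimethoxybenzaldehyde
Conditions: allyl bromide, K2CO3, DMF, 50 °C
Reagents that add atoms: allyl bromide, C=CCBr
Why: Williamson ether synthesis; the chelated 2-hydroxyl is the only acidic site and its potassium phenoxide is alkylated by the primary allylic bromide, which marks the oxygen that later becomes O1.

Step 2
Reactants: 3 (4-bromophenoxy)(tert-butyl)dimethylsilane; 2 2-(allyloxy)-4,6-dimethoxybenzaldehyde
Product: 6 (2-allyloxy-4,6-dimethoxyphenyl)[4-(tert-butyldimethylsilyloxy)phenyl]methyl acetate, via arylmagnesium bromide 4 (not isolated), via bromomagnesium alkoxide 5 (not isolated)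
Conditions: Mg, THF, 40 °C; then 2, THF, −20 → 0 °C; then Ac2O, DMAP (cat.), 0 °C → rt; aq NaHCO3
Reagents that add atoms: acetic anhydride, CC(=O)OC(C)=O
Why: Grignard addition to an aldehyde followed by O-acylation of the magnesium alkoxide in the same flask; the aryl silyl ether, the allyl ether and the methyl ethers are inert to both, and trapping the alkoxide avoids handling the acid-labile free benzhydrol. The carbinol centre is racemic and is erased in step 3.

Step 3
Reactants: 6 (2-allyloxy-4,6-dimethoxyphenyl)[4-(tert-butyldimethylsilyloxy)phenyl]methyl acetate
Product: 7 4-[(2-allyloxy-4,6-dimethoxyphenyl)methylidene]cyclohexa-2,5-dien-1-one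
Conditions: CsF, MeCN, 0 °C → rt; MeCN exchanged for toluene, filtered under argon, solution used at once
Reagents that add atoms: none
Why: Fluoride-triggered 1,6-elimination, the known way to release quinone methides from 4-silyloxybenzyl esters: cleavage of the Si–O bond frees the ring D phenoxide, whose lone pair expels the benzylic acetate. No acid is present, so no benzhydryl cation forms to alkylate ring A of a second molecule, and the three donor oxygens and two ortho substituents of ring A should keep the product in solution long enough for immediate use.

Step 4
Reactants: 7 4-[(2-allyloxy-4,6-dimethoxyphenyl)methylidene]cyclohexa-2,5-dien-1-one; 8 dimethylzinc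
Product: 10 4-[(1R)-1-(2-allyloxy-4,6-dimethoxyphenyl)ethyl]phenol, via methylzinc phenolate 9 (not isolated)
Conditions: Cu(OTf)2 (5 mol%), (S,R,R)-O,O'-(1,1'-binaphthyl-2,2'-diyl) N,N-bis(1-phenylethyl)phosphoramidite (10 mol%), toluene, −30 → 0 °C; sat. aq NH4Cl
Reagents that add atoms: none
Why: Proposed new method: dimethylzinc 8 reduces the divalent copper salt and transmetalates to a methyl complex of monovalent copper bearing the phosphoramidite, which coordinates the exocyclic C=C of 7 while a zinc centre binds the quinoid carbonyl oxygen and so restores some of the electrophilicity that donor ring A takes away. The π-complex should collapse to a σ-species with trivalent copper on the exocyclic carbon, and reductive elimination then joins CH3 to that carbon and leaves ring D aromatic as methylzinc phenolate 9, which aqueous NH4Cl protonates to 10. The closest known reactions are copper-catalysed enantioselective 1,6-additions of boryl and stabilised carbon nucleophiles to aryl para-quinone methides, and copper–phosphoramidite conjugate additions of dialkylzinc reagents to enones and dienones; transfer of an unstabilised methyl group from zinc to a quinone methide under such a catalyst has not been shown. No ring is closed. The one new stereocentre, the benzylic carbon, is set by catalyst control: the chiral ligand on copper chooses between the two enantiotopic faces of the exocyclic double bond of an achiral substrate. The step needs 1,6- over 1,2- and 1,4-addition, and the substrate secures this because attack at the exocyclic carbon is the only mode that aromatises ring D and soft organocopper species avoid the carbonyl carbon. The symmetric quinoid ring makes the two double-bond geometries identical, so the catalyst meets one substrate, and the ortho allyloxy and methoxy groups twist ring A out of plane, which gives the two faces a clear steric difference. Dimethylzinc has no β-hydrogen, so reduction of 7 cannot compete, and the allyl aryl ether is not a substrate for allylic substitution under these conditions.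

Step 5
Reactants: 10 4-[(1R)-1-(2-allyloxy-4,6-dimethoxyphenyl)ethyl]phenol
Product: 11 2-[(1R)-1-(4-hydroxyphenyl)ethyl]-3,5-dimethoxyphenol
Conditions: Pd(PPh3)4 (3 mol%), morpholine, THF, rt
Reagents that add atoms: none
Why: Tsuji–Trost deallylation; zerovalent palladium ionises the allyl aryl ether to a π-allyl complex of divalent palladium that morpholine captures irreversibly. No acid is involved, so the electron-rich diarylmethine, the methyl ethers and the stereocentre are not touched.

Step 6
Reactants: 11 2-[(1R)-1-(4-hydroxyphenyl)ethyl]-3,5-dimethoxyphenol
Product: 13 4-[(1R)-1-(3-acetyl-2-hydroxy-4,6-dimethoxyphenyl)ethyl]phenyl acetate, via difluoroboron chelate 12 (not isolated)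
Conditions: Ac2O, BF3·OEt2, CH2Cl2, 0 °C → rt; then aq NaOAc, THF, 40 °C
Reagents that add atoms: acetic anhydride, CC(=O)OC(C)=O
Why: Friedel–Crafts acylation of a phloroglucinol-type phenol; the ring D phenol is O-acetylated first, which withdraws its donor power from the stereocentre, and ring A is acylated at C4a, its only free position ortho to the hydroxyl. There the ketone is held as chelate 12, which is the sink of reversible acyl transfer and deactivates ring A against a second acylation and against ipso-protonation; aqueous acetate then frees 13. Material that loses the ring D acetate in the work-up converges with 13 in step 7.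

Step 7
Reactants: 13 4-[(1R)-1-(3-acetyl-2-hydroxy-4,6-dimethoxyphenyl)ethyl]phenyl acetate; 14 4-methoxybenzaldehyde
Product: 16 (2E)-1-{2-hydroxy-3-[(1R)-1-(4-hydroxyphenyl)ethyl]-4,6-dimethoxyphenyl}-3-(4-methoxyphenyl)prop-2-en-1-one, via deacetylated ketone 15 (not isolated)
Conditions: KOH (50% aq, excess), EtOH, rt; then 1 M HCl to pH 5, 0 °C
Reagents that add atoms: none
Why: Claisen–Schmidt condensation; hydroxide first saponifies the aryl acetate to 15, whose methyl ketone enolate adds to the non-enolisable aldehyde 14, and E1cB loss of water gives the E-enone. The diarylmethine C–H is far too weakly acidic for hydroxide, so the stereocentre is safe.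

Step 8
Reactants: 16 (2E)-1-{2-hydroxy-3-[(1R)-1-(4-hydroxyphenyl)ethyl]-4,6-dimethoxyphenyl}-3-(4-methoxyphenyl)prop-2-en-1-one
Product: 18 3-hydroxy-8-[(1R)-1-(4-hydroxyphenyl)ethyl]-5,7-dimethoxy-2-(4-methoxyphenyl)-4H-chromen-4-one, via trans-dihydroflavonol 17 (not isolated)
Conditions: 30% aq H2O2, NaOH, MeOH, 0 °C → rt; then dil. HCl
Reagents that add atoms: hydrogen peroxide, OO
Why: Algar–Flynn–Oyamada reaction; the 2'-phenoxide closes onto the β-carbon as hydroperoxide oxidises the α-carbon, which gives 17, and further oxidation under base gives the flavonol, removing the two transient ring stereocentres. Low temperature favours six-ring closure over the aurone pathway that a 6'-methoxy group encourages; the remote ring D phenoxide and the diarylmethine are not oxidised by alkaline peroxide.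

Step 9
Reactants: 18 3-hydroxy-8-[(1R)-1-(4-hydroxyphenyl)ethyl]-5,7-dimethoxy-2-(4-methoxyphenyl)-4H-chromen-4-one
Product: 19 3,5-dihydroxy-8-[(1R)-1-(4-hydroxyphenyl)ethyl]-7-methoxy-2-(4-methoxyphenyl)-4H-chromen-4-one
Conditions: BCl3, CH2Cl2, −78 → 0 °C; then H2O
Reagents that add atoms: none
Why: Chelation-controlled ether cleavage; boron bound to the C4 carbonyl activates only the peri methoxy group at C5, whose methyl is removed by chloride, while the C7 and ring B methyl ethers stay at low temperature. Ring A is now a vinylogous ester and no protic acid is present before the quench, so ionisation at the stereocentre is not expected.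

## Compound list

1 | 2-hydroxy-4,6-dimethoxybenzaldehyde | COc1cc(O)c(C=O)c(OC)c1 | starting material
2 | 2-(allyloxy)-4,6-dimethoxybenzaldehyde | COc1cc(OCC=C)c(C=O)c(OC)c1 | intermediate
3 | (4-bromophenoxy)(tert-butyl)dimethylsilane | CC(C)(C)[Si](C)(C)Oc1ccc(Br)cc1 | starting material
4 | [4-(tert-butyldimethylsilyloxy)phenyl]magnesium bromide | CC(C)(C)[Si](C)(C)Oc1ccc([Mg]Br)cc1 | intermediate (not isolated)
5 | bromomagnesium (2-allyloxy-4,6-dimethoxyphenyl)[4-(tert-butyldimethylsilyloxy)phenyl]methanolate, racemic | COc1cc(OCC=C)c(C(O[Mg]Br)c2ccc(O[Si](C)(C)C(C)(C)C)cc2)c(OC)c1 | intermediate (not isolated)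
6 | (2-allyloxy-4,6-dimethoxyphenyl)[4-(tert-butyldimethylsilyloxy)phenyl]methyl acetate, racemic | COc1cc(OCC=C)c(C(OC(C)=O)c2ccc(O[Si](C)(C)C(C)(C)C)cc2)c(OC)c1 | intermediate
7 | 4-[(2-allyloxy-4,6-dimethoxyphenyl)methylidene]cyclohexa-2,5-dien-1-one | COc1cc(OC)c(C=C2C=CC(=O)C=C2)c(OCC=C)c1 | intermediate
8 | dimethylzinc | C[Zn]C | starting material
9 | methylzinc 4-[(1R)-1-(2-allyloxy-4,6-dimethoxyphenyl)ethyl]phenolate | COc1cc(OC)c([C@H](C)c2ccc(O[Zn]C)cc2)c(OCC=C)c1 | intermediate (not isolated)
10 | 4-[(1R)-1-(2-allyloxy-4,6-dimethoxyphenyl)ethyl]phenol | COc1cc(OC)c([C@H](C)c2ccc(O)cc2)c(OCC=C)c1 | intermediate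
11 | 2-[(1R)-1-(4-hydroxyphenyl)ethyl]-3,5-dimethoxyphenol | COc1cc(O)c([C@H](C)c2ccc(O)cc2)c(OC)c1 | intermediate
12 | difluoroboron chelate of 13 (boron bridging the C8a oxygen and the acetyl oxygen) | CC1=[O+][B-](F)(F)Oc2c1c(OC)cc(OC)c2[C@H](C)c3ccc(OC(C)=O)cc3 | intermediate (not isolated)
13 | 4-[(1R)-1-(3-acetyl-2-hydroxy-4,6-dimethoxyphenyl)ethyl]phenyl acetate | COc1cc(OC)c(C(C)=O)c(O)c1[C@H](C)c2ccc(OC(C)=O)cc2 | intermediate
14 | 4-methoxybenzaldehyde | COc1ccc(C=O)cc1 | starting material
15 | 1-{2-hydroxy-3-[(1R)-1-(4-hydroxyphenyl)ethyl]-4,6-dimethoxyphenyl}ethan-1-one | COc1cc(OC)c(C(C)=O)c(O)c1[C@H](C)c2ccc(O)cc2 | intermediate (not isolated)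
16 | (2E)-1-{2-hydroxy-3-[(1R)-1-(4-hydroxyphenyl)ethyl]-4,6-dimethoxyphenyl}-3-(4-methoxyphenyl)prop-2-en-1-one | COc1ccc(/C=C/C(=O)c2c(OC)cc(OC)c([C@H](C)c3ccc(O)cc3)c2O)cc1 | intermediate
17 | (2S,3S)-3-hydroxy-8-[(1R)-1-(4-hydroxyphenyl)ethyl]-5,7-dimethoxy-2-(4-methoxyphenyl)-2,3-dihydro-4H-chromen-4-one, the 2,3-trans isomer shown, formed together with its (2R,3R) diastereomer | COc1ccc([C@@H]2Oc3c([C@H](C)c4ccc(O)cc4)c(OC)cc(OC)c3C(=O)[C@H]2O)cc1 | intermediate (not isolated)
18 | 3-hydroxy-8-[(1R)-1-(4-hydroxyphenyl)ethyl]-5,7-dimethoxy-2-(4-methoxyphenyl)-4H-chromen-4-one | COc1ccc(-c2oc3c([C@H](C)c4ccc(O)cc4)c(OC)cc(OC)c3c(=O)c2O)cc1 | intermediate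
19 | 3,5-dihydroxy-8-[(1R)-1-(4-hydroxyphenyl)ethyl]-7-methoxy-2-(4-methoxyphenyl)-4H-chromen-4-one | COc1ccc(-c2oc3c([C@H](C)c4ccc(O)cc4)c(OC)cc(O)c3c(=O)c2O)cc1 | target

## Step count and weak points

Total: 9 steps. Longest linear sequence: 9 steps, from 1 to 19; bromide 3 enters at step 2, dimethylzinc 8 at step 4 and aldehyde 14 at step 7.

Step 4 (key step, the one that carries the label Proposed new method). The most likely failure is methyl transfer that is too slow. Ring A's donor oxygens and the twisted aryl lower the electrophilicity of the exocyclic carbon, and methyl is the alkyl group least willing to leave zinc, so oligomerisation of the quinone methide and unselective background addition can overtake the catalytic cycle. The second risk is poor discrimination between the two faces.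

Fallback, by known chemistry (chiral phosphoric acid transfer hydrogenation of hydroxyphenyl-substituted 1,1-diarylethenes through a quinone methide ion pair). It sets out from alkoxide 5.
- Quenching 5 with aqueous NH4Cl instead of acetic anhydride gives the carbinol F1.
- MnO2 oxidises it to the benzophenone F2.
- Wittig methylenation with Ph3P=CH2 gives the 1,1-diarylethene silyl ether F3.
- TBAF frees the vinylphenol F4.
- A chiral BINOL-derived phosphoric acid protonates F4 to the methyl-substituted quinone methide ion pair and a Hantzsch ester delivers hydride to one face.

The methyl carbon is already in place and hydride is the nucleophile. The allyl ether survives, and the route is rejoined at 10.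

Step 3. Premature ionisation of the benzylic acetate during isolation of 6 (solvolysis, or alkylation of a second ring A), or oligomerisation and hydration of the quinone methide on concentration, would starve the key step.

Fallback: it again sets out from 5 through the carbinol F1. Treatment with sodium 4-methylbenzenesulfinate in aqueous acetic acid exchanges the hydroxyl for sulfinate by way of the stabilised cation, which the excess sulfinate traps faster than ring A. The resulting sulfone F5 does not ionise and can be purified and stored. CsF in MeCN then removes silicon, the phenoxide expels sulfinate, and the route is rejoined at 7 immediately before step 4.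

Step 6. Two processes threaten it: competing acylation at C6, para to the hydroxyl, and acid-induced ionisation of the C8–CH bond before ring A is deactivated, which would erode the enantiomeric purity or cleave the side chain.

Fallback, avoiding strong acid altogether; it sets out from 10.
- TBSCl and imidazole give the silyl ether F6.
- Pd(PPh3)4 and morpholine give the phenol F7.
- MgCl2, Et3N and paraformaldehyde in refluxing MeCN deliver a formyl group through the magnesium phenoxide only ortho to the hydroxyl, that is at C4a, giving the salicylaldehyde F8.
- MeMgBr gives the carbinol F9.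
- MnO2 gives the ketone F10.
- Under the conditions of step 7, hydroxide removes the aryl silyl ether, so F10 passes through 15 in the flask.

The route is rejoined at 16.

Step 8. Closure through the α-carbon to an aurone, favoured by the 6'-methoxy group, or over-oxidation of the chalcone can lower the efficiency.

Fallback, separating cyclisation from hydroxylation; it sets out from 16.
- One equivalent of Ac2O with Et3N at 0 °C acetylates the unhindered ring D phenol and leaves the chelated 2'-hydroxyl, giving the chalcone acetate F11.
- Catalytic I2 in DMSO at 120 °C closes and dehydrogenates it to the flavone F12.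
- Dimethyldioxirane epoxidises the C2–C3 double bond, and a trace of TsOH opens the epoxide to the flavonol acetate F13.
- K2CO3 in MeOH removes the acetate.

The route is rejoined at 18.

## Further compounds

F1 | step 4 | (2-allyloxy-4,6-dimethoxyphenyl)[4-(tert-butyldimethylsilyloxy)phenyl]methanol, racemic | COc1cc(OCC=C)c(C(O)c2ccc(O[Si](C)(C)C(C)(C)C)cc2)c(OC)c1
F2 | step 4 | (2-allyloxy-4,6-dimethoxyphenyl)[4-(tert-butyldimethylsilyloxy)phenyl]methanone | COc1cc(OCC=C)c(C(=O)c2ccc(O[Si](C)(C)C(C)(C)C)cc2)c(OC)c1
F3 | step 4 | tert-butyl{4-[1-(2-allyloxy-4,6-dimethoxyphenyl)ethenyl]phenoxy}dimethylsilane | COc1cc(OCC=C)c(C(=C)c2ccc(O[Si](C)(C)C(C)(C)C)cc2)c(OC)c1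
F4 | step 4 | 4-[1-(2-allyloxy-4,6-dimethoxyphenyl)ethenyl]phenol | COc1cc(OCC=C)c(C(=C)c2ccc(O)cc2)c(OC)c1
F5 | step 3 | tert-butyl{4-[(2-allyloxy-4,6-dimethoxyphenyl)(4-methylbenzenesulfonyl)methyl]phenoxy}dimethylsilane, racemic | COc1cc(OCC=C)c(C(c2ccc(O[Si](C)(C)C(C)(C)C)cc2)S(=O)(=O)c2ccc(C)cc2)c(OC)c1
F6 | step 6 | tert-butyl{4-[(1R)-1-(2-allyloxy-4,6-dimethoxyphenyl)ethyl]phenoxy}dimethylsilane | COc1cc(OC)c([C@H](C)c2ccc(O[Si](C)(C)C(C)(C)C)cc2)c(OCC=C)c1
F7 | step 6 | 2-{(1R)-1-[4-(tert-butyldimethylsilyloxy)phenyl]ethyl}-3,5-dimethoxyphenol | COc1cc(O)c([C@H](C)c2ccc(O[Si](C)(C)C(C)(C)C)cc2)c(OC)c1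
F8 | step 6 | 3-{(1R)-1-[4-(tert-butyldimethylsilyloxy)phenyl]ethyl}-2-hydroxy-4,6-dimethoxybenzaldehyde | COc1cc(OC)c(C=O)c(O)c1[C@H](C)c2ccc(O[Si](C)(C)C(C)(C)C)cc2
F9 | step 6 | 1-(3-{(1R)-1-[4-(tert-butyldimethylsilyloxy)phenyl]ethyl}-2-hydroxy-4,6-dimethoxyphenyl)ethan-1-ol, both carbinol epimers | COc1cc(OC)c(C(C)O)c(O)c1[C@H](C)c2ccc(O[Si](C)(C)C(C)(C)C)cc2
F10 | step 6 | 1-(3-{(1R)-1-[4-(tert-butyldimethylsilyloxy)phenyl]ethyl}-2-hydroxy-4,6-dimethoxyphenyl)ethan-1-one | COc1cc(OC)c(C(C)=O)c(O)c1[C@H](C)c2ccc(O[Si](C)(C)C(C)(C)C)cc2
F11 | step 8 | 4-[(1R)-1-{2-hydroxy-4,6-dimethoxy-3-[(2E)-3-(4-methoxyphenyl)prop-2-enoyl]phenyl}ethyl]phenyl acetate | COc1ccc(/C=C/C(=O)c2c(OC)cc(OC)c([C@H](C)c3ccc(OC(C)=O)cc3)c2O)cc1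
F12 | step 8 | 4-{(1R)-1-[5,7-dimethoxy-2-(4-methoxyphenyl)-4-oxo-4H-chromen-8-yl]ethyl}phenyl acetate | COc1ccc(-c2cc(=O)c3c(OC)cc(OC)c([C@H](C)c4ccc(OC(C)=O)cc4)c3o2)cc1
F13 | step 8 | 4-{(1R)-1-[3-hydroxy-5,7-dimethoxy-2-(4-methoxyphenyl)-4-oxo-4H-chromen-8-yl]ethyl}phenyl acetate | COc1ccc(-c2oc3c([C@H](C)c4ccc(OC(C)=O)cc4)c(OC)cc(OC)c3c(=O)c2O)cc1
A1 | alternative 1 | 2-[(1R)-1-(4-benzyloxyphenyl)ethyl]-5-ethoxy-3-(triisopropylsilyloxy)phenol | CCOc1cc(O)c([C@H](C)c2ccc(OCc3ccccc3)cc2)c(O[Si](C(C)C)(C(C)C)C(C)C)c1
A2 | alternative 1 | 3-ethoxycyclobut-2-en-1-one | CCOC1=CC(=O)C1
A3 | alternative 1 | {[(3R)-3-(4-benzyloxyphenyl)but-1-yn-1-yl]oxy}tri(propan-2-yl)silane | CC(C)[Si](OC#C[C@H](C)c1ccc(OCc2ccccc2)cc1)(C(C)C)C(C)C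
A4 | alternative 2 | (4S)-4-{(1R)-1-[2-(methoxymethoxy)-4,6-dimethoxyphenyl]ethyl}cyclohex-2-en-1-one | COCOc1cc(OC)cc(OC)c1[C@H](C)[C@@H]1C=CC(=O)CC1
A5 | alternative 2 | (3R)-3-[2-(methoxymethoxy)-4,6-dimethoxyphenyl]butanal | COCOc1cc(OC)cc(OC)c1[C@H](C)CC=O
A6 | alternative 2 | but-3-en-2-one | CC(=O)C=C
A7 | alternative 3 | (4R)-4-[4-(benzyloxy)phenyl]-5,7-dimethoxy-3,4-dihydro-2H-chromen-2-one | O=C1Oc2cc(OC)cc(OC)c2[C@H](C1)c1ccc(OCc2ccccc2)cc1
A8 | alternative 3 | 5,7-dimethoxy-2H-chromen-2-one | COc1cc(OC)c2ccc(=O)oc2c1
A9 | alternative 3 | [4-(benzyloxy)phenyl]boronic acid | OB(O)c1ccc(OCc2ccccc2)cc1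
A10 | alternative 3 | Rh(acac)(C2H4)2 | CC(=O)C=C(C)[O-].C=C.C=C.[Rh+]
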